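- Slowness in these flasks shows as a delay between substrate disappearing and target appearing. The clearest way to follow it is through the fraction left: the part of the charge not yet target.

| flask | substrate | reagent | temperature | remark | time |
|---|---|---|---|---|---|
| Sunday's | 0.025 M | 0.055 M | 94 °C | run made earlier |  |
| Saturday's | 0.10 M | 0.055 M | 102 °C | run made earlier |  |
| cedar | 0.050 M | 0.0550 M | 90 °C |  | 15 min |
| birch | 0.050 M | 0.0550 M | 105 °C |  | 15 min |

- Sunday's (time / min: target / %, substrate / %): 1.00: 1.4, 62.5; 1.33: 3.8, 55.1; 2.00: 7.7, 45.6; 3.00: 13.2, 33.1; 5.00: 25.7, 23.3; 8.00: 35.3, 16.7; 12.0: 43.5, 10.9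
- Saturday's (time / min: target / %, substrate / %): 0.333: 2.0, 76.0; 1.00: 5.1, 51.0; 1.50: 8.2, 40.6; 3.00: 17.9, 28.5; 4.00: 23.5, 23.3; 6.00: 28.9, 19.5

(standard deviation of a reading: 1 percentage point)

- percent here means substrate units held: one side product counts as two
- reactions considered so far: substrate <-> intermediate A; substrate + reagent <-> intermediate B; intermediate B -> intermediate C; intermediate A <-> intermediate D; intermediate C <-> intermediate E; intermediate C -> target; substrate + intermediate E -> side product

- which of the two there is more of at the end, counted by the substrate in each, cedar (side product / target)
- which of the two there is more of at the end, counted by the substrate in each, birch (side product / target)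
- target at the end, in percent of the substrate charged, cedar
- target at the end, in percent of the substrate charged, birch

- In the first instants of Sunday's run, substrate falls fast. After 1.00 min it reads 62.5% while target reads 1.4%, so 36.1% of the charge already sits in forms that are not read.
- By 5.00 min in Sunday's run, substrate reads 23.3% and target 25.7%, so the unread stock holds about half of the charge.
- From there to 12.0 min, target gains more than substrate loses, so the unread stock is now feeding target.
- Late in Sunday's run, the fraction left falls from 64.7% to 56.5% in 4.00 min. Read as a steady proportional fall, that is 0.0339 /min, which gives a left-halving time, the time in which the fraction left halves, of 20.5 min. This is a reading from two points and carries their scatter.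
- Carrying Sunday's last reading to 15 min gives 49.0% target. Cedar is cooler and holds twice Sunday's substrate, so this reckoning places cedar below that figure.
- Carrying Saturday's last reading to 15 min gives 47.6% for birch. Side product is not read in either run, so this reckoning gives no figure for it.
- The forecast says 38% for cedar and 50% for birch, slightly above this reckoning for birch. It puts target ahead in cedar and target ahead in birch, and of birch it says “target probably still leads”.
- Cedar gives 40.7% target and birch 53.3%, each ahead of side product, at 2.01% and 3.25%. The forecast stands on both marks and within both margins. With the other amounts and the time held, cedar's target moves by 6 points at reagent 0.0439 M or 0.0682 M; those are different flasks, and the forecast gives no figure for them.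

    substrate ⇌ intermediate A (K = 1.83, k = 0.00255 /s, Ea = 115 kJ/mol, ΔH = −4.00 kJ/mol)
    substrate + reagent ⇌ intermediate B (K = 27.5 /M, k = 0.0682 /M/s, Ea = 50.0 kJ/mol, ΔH = −41.0 kJ/mol)
    intermediate B → intermediate C (k = 0.00490 /s, Ea = 102 kJ/mol)
    intermediate A ⇌ intermediate D (K = 5.00, k = 2.42 × 10⁻⁴ /s, Ea = 99.0 kJ/mol, ΔH = −4.00 kJ/mol)
    intermediate C ⇌ intermediate E (K = 18.9, k = 0.00694 /s, Ea = 105 kJ/mol, ΔH = −48.0 kJ/mol)
    intermediate C → target (k = 0.0475 /s, Ea = 93.0 kJ/mol)
    substrate + intermediate E → side product (k = 0.0392 /M/s, Ea = 71.0 kJ/mol)
    (constants at 90 °C)

- At the start of birch, the forward step to intermediate B uses substrate at 0.63 of the forward rate of the step to intermediate A. Read at 4.0 min, the same flask holds 36.6% as intermediate A, more than its 28.3% target. Carried from birch's 39.9% target at 7.50 min, the left-halving time gives 53.4% at 15 min, beside the 53.3% found. Carried on to 1.0 h, it gives 89.8%, while that reading shows 70.8% target with 21.0% standing as intermediate D.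

The earlier runs and the new flask were generated by integration from invented constants; scatter was added.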